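- Ask first what the end state holds, then how fast the flask gets there.

| setting | north-west | south-west | south-east | south | red | grey | amber | green |
|---|---|---|---|---|---|---|---|---|
| first end groups | 0.12 M | 0.12 M | 0.12 M | 0.060 M | 0.12 M (fed, over 4.0 min) | 0.12 M | 0.12 M | 0.12 M |
| second end groups | 0.126 M | 0.18 M | 0.28 M | 0.126 M | 0.126 M | 0.126 M | 0.126 M (fed, over 4.0 min) | 0.126 M (fed, over 1.0 min) |
| remark | run made earlier | run made earlier | run made earlier | run made earlier | all else is in the flask from the start; the feed brings no volume worth counting | everything together at the start | all else is in the flask from the start; the feed brings no volume worth counting | all else is in the flask from the start; the feed brings no volume worth counting |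
| time |  |  |  |  | 5.0 min | 5.0 min | 5.0 min | 5.0 min |

| run | time / min | links / % | side product / % |
|---|---|---|---|
| north-west | 0.200 | 33 | 8 |
| north-west | 0.667 | 25 | 18 |
| north-west | 1.00 | 25 | 22 |
| north-west | 1.50 | 20 | 30 |
| north-west | 2.50 | 17 | 40 |
| north-west | 3.00 | 13 | 43 |
| south-west | 0.250 | 36 | 9 |
| south-west | 0.417 | 32 | 13 |
| south-west | 0.667 | 34 | 16 |
| south-west | 1.00 | 28 | 26 |
| south-west | 2.00 | 24 | 37 |
| south-west | 3.00 | 19 | 46 |
| south-east | 0.500 | 41 | 15 |
| south-east | 1.00 | 35 | 24 |
| south-east | 1.50 | 31 | 36 |
| south-east | 2.00 | 24 | 37 |
| south-east | 2.50 | 22 | 47 |
| south-east | 3.00 | 19 | 50 |
| south | 0.667 | 40 | 10 |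
| south | 1.33 | 36 | 17 |
| south | 2.00 | 31 | 24 |
| south | 2.50 | 30 | 32 |
| south | 3.00 | 27 | 34 |

(readings scatter by 1.5 percentage points)

- percent here means first end groups units held: one side product counts as two

- the best flask by share of links in links plus side product; "all alike" if 1.5 percentage points covers them all (red / grey / amber / green / all alike)
- share of links in links plus side product at the end, red
- share of links in links plus side product at the end, grey
- share of links in links plus side product at the end, amber
- share of links in links plus side product at the end, green

- From first to last reading links fall in each earlier run, so I expect a recipe to slow that loss, not to stop it.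
- One side product counts as two units, so I take it to form from one link and one first end group. That makes the attack on links a pseudo-first-order loss at fixed [first end groups], with one link lost for every two units of side product gained.
- In the north-west run, side product climbs from 22% to 43% between 1.00 min and 3.00 min. Over that stretch links average 19.0%, and what is neither link nor side product averages 48.5%.
- I assume that rest is free first end groups. Scaled to the full charge, these give my link half-life, the time in which attack at [first end groups] = 0.12 M halves the links: 1.22 min. It is a reading and carries the scatter.
- The bench rule says to dose slowly whatever attacks the product, so I favour the flask that feeds first end groups, red.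
- The rule has a border. Red's feed spans 3.29 of these half-lives. Green's feed, of second end groups, spans 0.822, so I expect green close to grey.
- I place amber below red: its first end groups stand at full charge from the start. This ranking is mine and carries no percentages.
- The forecast picks red, with 30% for red, 18% for grey, 23% for amber and 19.5% for green, on the ground that “Slow feeding keeps the free pool small”.
- The flasks give 29.9% for red, 16.2% for grey, 23.8% for amber and 18.0% for green, so red leads.

    first end groups + second end groups ⇌ links + released group (K = 0.230, k = 4.20 M⁻¹ s⁻¹)
    2 first end groups → homo dimer (k = 0.0110 M⁻¹ s⁻¹)
    first end groups + links → side product (k = 0.100 M⁻¹ s⁻¹)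

- Now take red with 0.072 M of first end groups. My half-life scales inversely with the charge and becomes 2.03 min. Reckoned at full charge, the stretch after the feed then counts 0.493 half-lives, against 0.822 for red. This neighbour reaches a share of 46.5%, above red's 29.9%. It ends with links at 27.0% and side product at 31.1% of its own charge.

(Readings and results were computed on assumed constants; scatter was added.)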